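**Strategy.** Ring A is cut away from a ring B cyclohexenone, so that C9–C11, C10–C1 and C4=C5 all arise in one operation from (S)-3,4-dimethylcyclohex-2-en-1-one. The feature used is that C9, a quaternary carbon, is flanked by C8 (the methyl-bearing stereocentre) and by C10, from which ring A grows through C1. Copper-catalysed vinyl addition at C9, opposite the C8 methyl, leaves an enolate fixed at C10. This enolate adds to an α-silyl ethyl vinyl ketone, and base then removes silicon and closes ring A by aldol condensation. Only C8 is made beforehand, by enamine catalysis. The C6 oxygen introduced later steers both formation of the 5(10)-dienolate and the C4 hydroxymethylation.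

Key step: step 7

Remarks on the chemistry:
- Halimane numbering is used for the bicyclic compounds; β is the face of the C17 and C20 methyl groups, α the face of C11 and of the C6 oxygen.
- Assumption: the (R)-configured prolinol ether is taken to give the (S)-aldehyde in step 1, following the usual enamine shielding model; if the sense were opposite, the antipodal catalyst would be used.
- C10 is drawn with H α (C1 trans to the C9 vinyl group), the arrangement expected after equilibration in base. It becomes sp2 in step 11, so either C10 epimer can be carried forward.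

Step 1
Reactants: 1 propanal; 2 but-3-en-2-one
Product: 3 (S)-2-methyl-5-oxohexanal
Conditions: (R)-2-(methoxydiphenylmethyl)pyrrolidine (5 mol%), ethyl 3,4-dihydroxybenzoate (20 mol%), neat, 4 °C
Reagents that add atoms: none
Why: Enamine-catalysed Michael addition, in which the E-enamine of propanal should add to the enone on the face away from the diarylmethyl group and so set the future C8 stereocentre as S.

Step 2
Reactants: 3 (S)-2-methyl-5-oxohexanal
Product: 4 (S)-4-methylcyclohex-2-en-1-one
Conditions: LiOH·H2O (0.1 equiv), i-PrOH, rt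
Reagents that add atoms: none
Why: Intramolecular aldol condensation (6-(enolendo)-exo-trig) of the methyl ketone onto the aldehyde, where mild base should close the ring faster than it enolises the aldehyde, so the stereocentre (γ to the carbonyl afterwards) is kept.

Step 3
Reactants: 4 (S)-4-methylcyclohex-2-en-1-one
Product: 5 trimethyl{[(3R,4S)-3,4-dimethylcyclohex-1-en-1-yl]oxy}silane
Conditions: MeMgBr, CuBr·SMe2 (5 mol%), TMSCl, DMPU, THF, −78 °C; Et3N/pentane work-up
Reagents that add atoms: methylmagnesium bromide C[Mg]Br; chlorotrimethylsilane C[Si](C)(C)Cl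
Why: Copper-catalysed conjugate addition with in situ silylation traps the enolate as a single regioisomer; methyl should enter mainly trans to the C4 methyl, but that carbon becomes sp2 in step 4, so its configuration does not matter.

Step 4
Reactants: 5 trimethyl{[(3R,4S)-3,4-dimethylcyclohex-1-en-1-yl]oxy}silane
Product: 6 (S)-3,4-dimethylcyclohex-2-en-1-one
Conditions: Pd(OAc)2 (10 mol%), O2 (1 atm), DMSO, rt
Reagents that add atoms: none
Why: Saegusa–Ito oxidation, in which the palladium enolate at C2 can only lose the hydrogen at C3, restoring the enone with its new β-methyl group and leaving the C4 (future C8) stereocentre untouched.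

Step 5
Reactants: 7 (1-bromovinyl)trimethylsilane; 1 propanal
Product: 9 2-(trimethylsilyl)pent-1-en-3-ol (racemic), via Grignard reagent 8 (not isolated)
Conditions: Mg, THF, reflux; then 1, 0 °C; aq. NH4Cl
Reagents that add atoms: none
Why: Grignard formation from the α-bromovinylsilane and 1,2-addition to the aldehyde, a standard entry to 2-silyl allylic alcohols.

Step 6
Reactants: 9 2-(trimethylsilyl)pent-1-en-3-ol
Product: 10 2-(trimethylsilyl)pent-1-en-3-one
Conditions: Dess–Martin periodinane, CH2Cl2, 0 °C → rt; used at once
Reagents that add atoms: none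
Why: Dess–Martin oxidation of the secondary allylic alcohol under non-basic conditions, which should spare the polymerisation-prone α-silyl enone.

Step 7
Reactants: 6 (S)-3,4-dimethylcyclohex-2-en-1-one; 11 vinylmagnesium bromide; 10 2-(trimethylsilyl)pent-1-en-3-one
Product: 14 (4aS,5R,6S)-5-ethenyl-1,5,6-trimethyl-4,4a,5,6,7,8-hexahydronaphthalen-2(3H)-one (halimane numbering 8S,9R,10S), via magnesium enolate 12 (not isolated), via silyl diketone 13 (not isolated)
Conditions: 11 (1.3 equiv), CuBr·SMe2 (10 mol%), THF, −78 → −40 °C; then 10, −78 → −20 °C; then KOH, MeOH, 65 °C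
Reagents that add atoms: none
Why: Copper-catalysed 1,4-addition of the vinyl Grignard reagent to the β-methyl enone creates quaternary C9 and leaves a magnesium enolate fixed at C5=C10, which adds through C10 to the α-silyl vinyl ketone (silicon stabilises the new carbanion and suppresses polymerisation); KOH in methanol then cleaves the C–Si bond, the ethyl ketone enolate (C4) attacks the ring carbonyl C5 and dehydration gives the C4=C5 enone, i.e. conjugate addition with enolate trapping followed by Robinson annulation. Ring A closes in a 6-(enolendo)-exo-trig aldol mode. C9 is controlled by the C8 methyl: A(1,2) strain with the neighbouring vinylic methyl holds it pseudoaxial in the enone and the nucleophile adds axially on the opposite face, placing C11 trans to C17 and C17 cis to C20. C10 is set under equilibrating base (α to the ketone before closure, γ to the enone after) and should settle with C1 equatorial, trans to the vinyl group; it is erased later when C10 becomes sp2. The step needs 1,4- over 1,2-addition (secured by copper), reaction at C10 and not at C6 (secured by the regiospecific enolate, since base alone could not select the hindered α-carbon) and the six-membered aldol closure that leads to the conjugated tetrasubstituted enone.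

Step 8
Reactants: 14 bicyclic enone
Product: 15 3-ethoxy-3,5-diene (dienol ethyl ether of 14)
Conditions: HC(OEt)3, p-TsOH·H2O (cat.), EtOH/1,4-dioxane, rt; Et3N quench
Reagents that add atoms: triethyl orthoformate CCOC(OCC)OCC
Why: Acid-catalysed dienol ether formation under equilibrating conditions, which for a 10-H 4-en-3-one should favour the transoid 3,5-diene over the cisoid 3,5(10)-diene.

Step 9
Reactants: 15 3-ethoxy-3,5-diene
Product: 16 (6S,8S,9R,10S)-6α-hydroxy-4-en-3-one
Conditions: m-CPBA (1.05 equiv), THF/H2O (9:1), 0 °C; aq. NaHCO3/Na2S2O3 work-up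
Reagents that add atoms: m-chloroperbenzoic acid OOC(=O)c1cccc(Cl)c1; water O
Why: Vinylogous Rubottom-type oxidation, in which the peracid attacks the electron-rich diene at C6 far faster than the isolated vinyl group and hydrolysis returns the enone; axial attack on the half-chair with equatorial C8 methyl comes from the α face (syn to H8 and H10, the analogue of 6-hydroxylation of steroidal dienol ethers), whereas axial attack from the β face would need the C8 methyl axial and would meet it, so the 6α (6S) alcohol should form.

Step 10
Reactants: 16 6α-hydroxy-4-en-3-one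
Product: 17 6α-(tert-butyldimethylsilyloxy)-4-en-3-one
Conditions: TBSOTf, 2,6-lutidine, CH2Cl2, −78 → 0 °C
Reagents that add atoms: tert-butyldimethylsilyl triflate CC(C)(C)[Si](C)(C)OS(=O)(=O)C(F)(F)F
Why: Silylation of the hindered axial secondary alcohol with the silyl triflate removes the acidic O–H and installs the bulky axial group that is used in step 11.

Step 11
Reactants: 17 6α-silyloxy-4-en-3-one
Product: 19 (4S,6S,8S,9R)-6α-(tert-butyldimethylsilyloxy)-4β-(hydroxymethyl)-4α-methyl-5(10)-en-3-one (C19 alcohol), via potassium dienolate 18 (not isolated)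
Conditions: KOt-Bu (1.05 equiv), THF, 0 °C, 1 h; then monomeric CH2O (THF solution from cracked paraformaldehyde), −78 °C; AcOH quench at −78 °C
Reagents that add atoms: formaldehyde C=O
Why: Deconjugative α-hydroxymethylation (aldol addition of a thermodynamic extended enolate at its α-carbon): the axial 6α-silyloxy group puts H6 in the enone plane where it is not acidic, so equilibration should give the 3,5(10)-dienolate by loss of the axial H10, and formaldehyde should add to C4 on the β face, anti to the axial C6 silyloxy group, giving the 4S centre and the C5=C10 alkene.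

Step 12
Reactants: 20 3-(4-hydroxyphenyl)propanoic acid
Product: 22 3-[4-(triisopropylsilyloxy)phenyl]propanoic acid, via bis-silyl derivative 21 (not isolated)
Conditions: TIPSCl (2.2 equiv), imidazole, DMF, rt; then K2CO3 (cat.), MeOH/THF/H2O, 0 °C
Reagents that add atoms: chlorotriisopropylsilane CC(C)[Si](Cl)(C(C)C)C(C)C
Why: Exhaustive silylation followed by selective solvolysis of the labile silyl ester, which leaves the aryl silyl ether in place.

Step 13
Reactants: 19 C19 alcohol; 22 3-[4-(triisopropylsilyloxy)phenyl]propanoic acid
Product: 23 C19 ester (9-vinyl, 6-OTBS, aryl OTIPS)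
Conditions: EDC·HCl, DMAP, CH2Cl2, 0 °C → rt
Reagents that add atoms: none
Why: Steglich esterification of the primary neopentyl alcohol; C4 has no hydrogen, so the β-acyloxy ketone cannot eliminate, and acylation also blocks retro-aldol loss of formaldehyde.

Step 14
Reactants: 23 C19 ester; 24 4-bromofuran-2(5H)-one
Product: 26 bis-silyl ether of the target, via B-alkyl borane 25 (not isolated)
Conditions: 9-BBN (1.3 equiv), THF, 0 °C → rt; then 24, Pd(dppf)Cl2 (5 mol%), AsPh3 (10 mol%), K3PO4 (3 M aq.), DMF, rt
Reagents that add atoms: none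
Why: Anti-Markovnikov hydroboration of the monosubstituted alkene (the tetrasubstituted C5=C10 alkene is inert and the α-quaternary C3 ketone should be reduced much more slowly) followed by B-alkyl Suzuki–Miyaura coupling with the β-bromobutenolide, which adds oxidatively with ease; phosphate base at room temperature should spare the ester and both silyl ethers.

Step 15
Reactants: 26 bis-silyl ether of the target
Product: 27 CNP0301014.1 (4S,6S,8S,9R)
Conditions: Bu4NF, AcOH (1:1), THF, 0 °C → rt
Reagents that add atoms: none
Why: Fluoride-mediated desilylation buffered with acetic acid should remove the aryl and the secondary silyl ether without base-induced damage to the butenolide, the ester or the allylic alcohol, and it touches no stereocentre.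

**Compound list**

1 | propanal | CCC=O | starting material
2 | but-3-en-2-one | CC(=O)C=C | starting material
3 | (S)-2-methyl-5-oxohexanal | C[C@H](C=O)CCC(C)=O | intermediate
4 | (S)-4-methylcyclohex-2-en-1-one | C[C@H]1CCC(=O)C=C1 | intermediate
5 | trimethyl{[(3R,4S)-3,4-dimethylcyclohex-1-en-1-yl]oxy}silane | C[C@H]1CCC(O[Si](C)(C)C)=C[C@@H]1C | intermediate
6 | (S)-3,4-dimethylcyclohex-2-en-1-one | C[C@H]1CCC(=O)C=C1C | intermediate
7 | (1-bromovinyl)trimethylsilane | C=C(Br)[Si](C)(C)C | starting material
8 | [1-(trimethylsilyl)ethenyl]magnesium bromide | C=C([Mg]Br)[Si](C)(C)C | intermediate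
9 | 2-(trimethylsilyl)pent-1-en-3-ol (racemic) | CCC(O)C(=C)[Si](C)(C)C | intermediate
10 | 2-(trimethylsilyl)pent-1-en-3-one | CCC(=O)C(=C)[Si](C)(C)C | intermediate
11 | vinylmagnesium bromide | C=C[Mg]Br | starting material
12 | bromomagnesium enolate (C5=C10) of (8S,9R)-3-ethenyl-3,4-dimethylcyclohexanone | C[C@H]1CCC(O[Mg]Br)=C[C@]1(C)C=C | intermediate
13 | (8S,9R)-3-ethenyl-3,4-dimethyl-2-[3-oxo-2-(trimethylsilyl)pentyl]cyclohexanone (C10 and the silylated carbon not defined) | C[C@H]1CCC(=O)C(CC(C(=O)CC)[Si](C)(C)C)[C@]1(C)C=C | intermediate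
14 | (4aS,5R,6S)-5-ethenyl-1,5,6-trimethyl-4,4a,5,6,7,8-hexahydronaphthalen-2(3H)-one (8S,9R,10S) | C[C@H]1CCC2=C(C)C(=O)CC[C@H]2[C@]1(C)C=C | intermediate
15 | 3-ethoxy-3,5-diene, dienol ethyl ether of 14 (8S,9R,10S) | C[C@H]1CC=C2C(C)=C(OCC)CC[C@H]2[C@]1(C)C=C | intermediate
16 | (6S,8S,9R,10S)-6α-hydroxy-4-en-3-one | C[C@H]1C[C@H](O)C2=C(C)C(=O)CC[C@H]2[C@]1(C)C=C | intermediate
17 | 6α-O-TBS ether of 16 | C[C@H]1C[C@H](O[Si](C)(C)C(C)(C)C)C2=C(C)C(=O)CC[C@H]2[C@]1(C)C=C | intermediate
18 | potassium 3,5(10)-dienolate of 17 | C[C@H]1C[C@H](O[Si](C)(C)C(C)(C)C)C2=C(CCC([O-])=C2C)[C@]1(C)C=C.[K+] | intermediate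
19 | (4S,6S,8S,9R)-6α-(TBS-oxy)-4β-(hydroxymethyl)-4α,8β,9β-trimethyl-9α-vinyl-5(10)-en-3-one | C[C@H]1C[C@H](O[Si](C)(C)C(C)(C)C)C2=C(CCC(=O)[C@]2(C)CO)[C@]1(C)C=C | intermediate
20 | 3-(4-hydroxyphenyl)propanoic acid | OC(=O)CCc1ccc(O)cc1 | starting material
21 | triisopropylsilyl 3-[4-(triisopropylsilyloxy)phenyl]propanoate | CC(C)[Si](C(C)C)(C(C)C)OC(=O)CCc1ccc(O[Si](C(C)C)(C(C)C)C(C)C)cc1 | intermediate
22 | 3-[4-(triisopropylsilyloxy)phenyl]propanoic acid | OC(=O)CCc1ccc(O[Si](C(C)C)(C(C)C)C(C)C)cc1 | intermediate
23 | C19 3-[4-(triisopropylsilyloxy)phenyl]propanoate of 19 | C[C@H]1C[C@H](O[Si](C)(C)C(C)(C)C)C2=C(CCC(=O)[C@]2(C)COC(=O)CCc2ccc(O[Si](C(C)C)(C(C)C)C(C)C)cc2)[C@]1(C)C=C | intermediate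
24 | 4-bromofuran-2(5H)-one | O=C1C=C(Br)CO1 | starting material
25 | C12 B-alkyl-9-borabicyclo[3.3.1]nonane from 23 | C[C@H]1C[C@H](O[Si](C)(C)C(C)(C)C)C2=C(CCC(=O)[C@]2(C)COC(=O)CCc2ccc(O[Si](C(C)C)(C(C)C)C(C)C)cc2)[C@]1(C)CCB1C2CCCC1CCC2 | intermediate
26 | 6-O-TBS, aryl O-TIPS ether of the target | C[C@H]1C[C@H](O[Si](C)(C)C(C)(C)C)C2=C(CCC(=O)[C@]2(C)COC(=O)CCc2ccc(O[Si](C(C)C)(C(C)C)C(C)C)cc2)[C@]1(C)CCC1=CC(=O)OC1 | intermediate
27 | CNP0301014.1 (4S,6S,8S,9R) | C[C@H]1C[C@H](O)C2=C(CCC(=O)[C@]2(C)COC(=O)CCc2ccc(O)cc2)[C@]1(C)CCC1=CC(=O)OC1 | target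

**Step count.** Total: 15 steps. Longest linear sequence: 12 steps (1–4, 7–11, 13–15).

**Steps most likely to fail**

Step 11. Proton abstraction may occur at C2 or C6 instead of C10, the aldol adduct may revert to dienolate and formaldehyde, or attack may come partly from the α face. The fallback replaces the reversible aldol by an irreversible alkylation. It sets out from 17: the thermodynamic sodium dienolate (NaH, THF/DMF, rt) is alkylated at C4 with 4-methoxybenzyl chloromethyl ether (classical deconjugative alkylation) to give the C19 4-methoxybenzyl ether F1. Oxidative cleavage with DDQ (CH2Cl2/pH 7 buffer) then comes back to the route at 19.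

Step 14. The borane may reduce the C3 ketone in competition with hydroboration of the hindered vinyl group, and the alkylborane may suffer protodeboronation before coupling. The fallback accepts the reduction and restores the ketone afterwards. It sets out from 19: excess 9-BBN (THF, 40 °C) reduces C3 and hydroborates the vinyl group, and the same Suzuki–Miyaura coupling with 24 gives the 3,19-diol F4 (C3 configuration immaterial). Selective Steglich acylation of the primary alcohol with 22 (EDC·HCl, DMAP, 0 °C) gives the 19-monoester F5. Dess–Martin oxidation of the C3 carbinol then comes back to the route at 26.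

Step 9. Facial selectivity at C6 may be poor or reversed if the reacting half-chair differs from the one assumed. The fallback corrects the configuration by inversion instead of relying on the oxidation. It sets out from 15: the same oxidation is run, and if the 6β-alcohol F2 prevails it is inverted by Mitsunobu reaction (4-nitrobenzoic acid, PPh3, DIAD, THF) to the 6α 4-nitrobenzoate F3. Methanolysis (K2CO3, MeOH) then comes back to the route at 16.

Further compounds
F1 | step 11 | C19 4-methoxybenzyl ether of 19 | C[C@H]1C[C@H](O[Si](C)(C)C(C)(C)C)C2=C(CCC(=O)[C@]2(C)COCc2ccc(OC)cc2)[C@]1(C)C=C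
F2 | step 9 | (6R,8S,9R,10S)-6β-hydroxy-4-en-3-one, C6 epimer of 16 | C[C@H]1C[C@@H](O)C2=C(C)C(=O)CC[C@H]2[C@]1(C)C=C
F3 | step 9 | 6α 4-nitrobenzoate of 16 | C[C@H]1C[C@H](OC(=O)c3ccc(cc3)[N+](=O)[O-])C2=C(C)C(=O)CC[C@H]2[C@]1(C)C=C
F4 | step 14 | 3,19-diol with butenolide side chain, 6-O-TBS (C3 not defined) | C[C@H]1C[C@H](O[Si](C)(C)C(C)(C)C)C2=C(CCC(O)[C@]2(C)CO)[C@]1(C)CCC1=CC(=O)OC1
F5 | step 14 | 3-hydroxy 19-monoester, 6-O-TBS, aryl O-TIPS (C3 not defined) | C[C@H]1C[C@H](O[Si](C)(C)C(C)(C)C)C2=C(CCC(O)[C@]2(C)COC(=O)CCc2ccc(O[Si](C(C)C)(C(C)C)C(C)C)cc2)[C@]1(C)CCC1=CC(=O)OC1
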